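**Strategy.** Everything rests on opening the cis-fused α-methylene-γ-butyrolactone on the cyclopentane ring at two bonds: the lactone O–C bond at the ring carbinol carbon, and the bond between the exo-methylene-bearing carbon and the carbonyl carbon. The whole O–C=O unit then comes from CO2. The precursor is a spiro[4.5]decene that carries a 1-bromovinyl group and, trans to it on the neighbouring cyclopentane carbon, a tosylate. Bromine–lithium exchange, capture of CO2 and intramolecular SN2 displacement by the new carboxylate build the lactone in one operation. The inversion at the carbinol carbon turns the trans pair (from an Evans syn aldol) into the cis ring fusion.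

Key step: step 17

Remark on the chemistry: the sense of induction in step 1 is assigned from the usual face-shielding model of the diarylprolinol silyl ether; should the opposite sense be found, the (S)-configured catalyst would be used. Chloroacetaldehyde 11 is used as the anhydrous monomer, freshly distilled from its commercial aqueous solution.

**Step 1**
Reactants: 1 (E)-but-2-enal; 2 tert-butyl 3-oxobutanoate
Product: 5 (5S)-5-methylcyclohex-2-en-1-one, via Michael adduct 3 (not isolated), via cyclic keto ester 4 (not isolated)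
Conditions: (R)-2-{bis[3,5-bis(trifluoromethyl)phenyl][(trimethylsilyl)oxy]methyl}pyrrolidine (10 mol %), neat, 25 °C; then TsOH·H2O (20 mol %), toluene, 80 °C
Reagents that add atoms: none
Why: Iminium-catalysed Michael addition of the β-keto ester to the enal on the face left open by the diaryl(silyloxy)methyl group should set the methyl-bearing stereocentre, and acid then drives intramolecular aldol condensation, tert-butyl ester cleavage and decarboxylation (organocatalytic Michael/aldol cascade).

**Step 2**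
Reactants: 6 3-bromobut-3-en-1-ol
Product: 7 3-bromobut-3-enoic acid
Conditions: TEMPO (cat.), PhI(OAc)2 (2.2 equiv), MeCN/H2O, 25 °C
Reagents that add atoms: water, O
Why: Oxoammonium oxidation of the primary alcohol through the aldehyde hydrate should give the acid without touching the vinyl bromide (TEMPO/PhI(OAc)2 oxidation).

**Step 3**
Reactants: 7 3-bromobut-3-enoic acid; 8 (4R)-4-benzyl-1,3-oxazolidin-2-one
Product: 10 (4R)-4-benzyl-3-(3-bromobut-3-enoyl)-1,3-oxazolidin-2-one, via mixed pivalic anhydride 9 (not isolated)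
Conditions: t-BuCOCl, Et3N, THF, −78 → 0 °C; then 8 pre-treated with n-BuLi, THF, −78 °C
Reagents that add atoms: none
Why: Acylation of the lithiated oxazolidinone by the mixed anhydride at low temperature should avoid conjugation of the β,γ-unsaturated acyl group (N-acylation of an Evans auxiliary).

**Step 4**
Reactants: 10 (4R)-4-benzyl-3-(3-bromobut-3-enoyl)-1,3-oxazolidin-2-one; 11 2-chloroacetaldehyde
Product: 13 (4R)-4-benzyl-3-[(2R,3R)-2-(1-bromoethenyl)-4-chloro-3-hydroxybutanoyl]-1,3-oxazolidin-2-one, via boron enolate 12 (not isolated)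
Conditions: n-Bu2BOTf, i-Pr2NEt, CH2Cl2, −78 → 0 °C; 11, −78 °C; then pH 7 buffer, MeOH, H2O2, 0 °C
Reagents that add atoms: none
Why: The (Z)-boron enolate should add through a Zimmerman–Traxler chair on the enolate face away from the benzyl group, giving the syn aldol and setting both the bromovinyl-bearing carbon and the carbinol carbon (Evans aldol reaction).

**Step 5**
Reactants: 13 syn aldol adduct
Product: 14 (4R)-4-benzyl-3-[(2R,3R)-2-(1-bromoethenyl)-4-chloro-3-(triethylsilyloxy)butanoyl]-1,3-oxazolidin-2-one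
Conditions: Et3SiOTf, 2,6-lutidine, CH2Cl2, −78 °C
Reagents that add atoms: triethylsilyl trifluoromethanesulfonate, CC[Si](CC)(CC)OS(=O)(=O)C(F)(F)F
Why: Silylation of the secondary alcohol blocks retro-aldol cleavage and epoxide formation from the chlorohydrin (silyl ether protection).

**Step 6**
Reactants: 14 silylated aldol adduct
Product: 15 (2S,3R)-2-(1-bromoethenyl)-4-chloro-3-(triethylsilyloxy)butan-1-ol
Conditions: LiBH4, MeOH (1 equiv), Et2O, 0 °C
Reagents that add atoms: none
Why: LiBH4 should reduce the N-acyl oxazolidinone to the primary alcohol and release the auxiliary without touching the chloride or the vinyl bromide (reductive auxiliary removal).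

**Step 7**
Reactants: 15 primary alcohol
Product: 16 (2S,3R)-2-(1-bromoethenyl)-4-chloro-3-(triethylsilyloxy)butyl trifluoromethanesulfonate
Conditions: Tf2O, 2,6-lutidine, CH2Cl2, −78 °C; used at once
Reagents that add atoms: trifluoromethanesulfonic anhydride, O=S(=O)(OS(=O)(=O)C(F)(F)F)C(F)(F)F
Why: The triflate supplies the reactivity needed to alkylate an enolate at a β-branched primary carbon (O-sulfonylation).

**Step 8**
Reactants: 5 (5S)-5-methylcyclohex-2-en-1-one; 16 primary triflate
Product: 18 (2S,3S,5R,10S)-2-(1-bromoethenyl)-10-methyl-3-(triethylsilyloxy)spiro[4.5]dec-7-en-6-one, via monoalkylated enone 17 (not isolated)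
Conditions: LiN(i-Pr)2 (1.05 equiv), THF, −78 °C; 16, −78 → −30 °C; then LiN(i-Pr)2 (1.2 equiv), HMPA, −78 → 25 °C
Reagents that add atoms: none
Why: Kinetic α′-alkylation by the triflate is followed by a second α′-deprotonation and 5-exo-tet displacement of chloride on the enolate face anti to the adjacent methyl group, so the CH2 on the carbinol side should end trans to methyl at the spiro centre (spiroannulation by double enolate alkylation).

**Step 9**
Reactants: 19 tributyl(iodomethyl)stannane; 20 (4-methoxyphenyl)methanol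
Product: 21 tributyl{[(4-methoxybenzyl)oxy]methyl}stannane
Conditions: NaH, THF/DMF, 0 → 25 °C
Reagents that add atoms: none
Why: The sodium alkoxide displaces the primary iodide (Williamson ether synthesis).

**Step 10**
Reactants: 18 spiro enone; 21 alkoxymethylstannane
Product: 22 (2S,3S,5R,10S)-2-(1-bromoethenyl)-6-{[(4-methoxybenzyl)oxy]methyl}-10-methyl-3-(triethylsilyloxy)spiro[4.5]dec-7-en-6-ol (both C6 epimers)
Conditions: 21, n-BuLi, THF, −78 °C, 10 min; then 18, −78 °C; aq. NH4Cl
Reagents that add atoms: none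
Why: Tin–lithium exchange gives the α-alkoxymethyllithium, which should add 1,2 to the enone carbonyl faster than it exchanges with the vinyl bromide at −78 °C; the new carbinol centre is lost in the next step (α-alkoxyorganolithium addition).

**Step 11**
Reactants: 22 tertiary allylic alcohol
Product: 23 (2S,3S,5R,10S)-2-(1-bromoethenyl)-6-{[(4-methoxybenzyl)oxy]methyl}-10-methyl-3-(triethylsilyloxy)spiro[4.5]dec-6-en-8-one
Conditions: IBX, DMSO, 55 °C
Reagents that add atoms: none
Why: The iodine-bound tertiary allylic alcohol should undergo 1,3-transposition and oxidation to the β-substituted enone (Babler–Dauben-type oxidative transposition).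

**Step 12**
Reactants: 23 transposed enone
Product: 24 (2S,3S,5R,9S,10R)-2-(1-bromoethenyl)-9-hydroxy-6-{[(4-methoxybenzyl)oxy]methyl}-10-methyl-3-(triethylsilyloxy)spiro[4.5]dec-6-en-8-one
Conditions: KN(SiMe3)2, THF, −78 °C; 3-phenyl-2-(phenylsulfonyl)oxaziridine, −78 °C; aq. NH4Cl
Reagents that add atoms: 3-phenyl-2-(phenylsulfonyl)oxaziridine, O=S(=O)(c1ccccc1)N1OC1c1ccccc1
Why: The kinetic α′-enolate should be oxidised on the face anti to the adjacent methyl group, placing the new hydroxyl trans to methyl (Davis oxidation).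

**Step 13**
Reactants: 24 α′-hydroxy enone
Product: 25 (2S,3S,5R,8S,9S,10R)-2-(1-bromoethenyl)-6-{[(4-methoxybenzyl)oxy]methyl}-10-methyl-3-(triethylsilyloxy)spiro[4.5]dec-6-ene-8,9-diol
Conditions: NaBH4, CeCl3·7H2O, MeOH, −78 → −40 °C
Reagents that add atoms: none
Why: Selective 1,2-reduction with axial hydride delivery should give the equatorial allylic alcohol trans to the neighbouring hydroxyl (Luche reduction).

**Step 14**
Reactants: 25 trans-diol
Product: 26 (2S,3S,5R,8S,9S,10R)-2-(1-bromoethenyl)-8,9-bis(tert-butyldimethylsilyloxy)-6-{[(4-methoxybenzyl)oxy]methyl}-10-methyl-3-(triethylsilyloxy)spiro[4.5]dec-6-ene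
Conditions: t-BuMe2SiOTf (3 equiv), 2,6-lutidine, CH2Cl2, −20 → 0 °C
Reagents that add atoms: tert-butyldimethylsilyl trifluoromethanesulfonate, CC(C)(C)[Si](C)(C)OS(=O)(=O)C(F)(F)F
Why: Both secondary hydroxyls are silylated so that only the cyclopentane oxygen can later be freed (silyl ether protection).

**Step 15**
Reactants: 26 tris-silyl ether
Product: 27 (2S,3S,5R,8S,9S,10R)-2-(1-bromoethenyl)-8,9-bis(tert-butyldimethylsilyloxy)-6-{[(4-methoxybenzyl)oxy]methyl}-10-methylspiro[4.5]dec-6-en-3-ol
Conditions: PPTS (0.2 equiv), MeOH/CH2Cl2, 0 °C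
Reagents that add atoms: none
Why: Acid methanolysis should cleave the secondary triethylsilyl ether much faster than the secondary tert-butyldimethylsilyl ethers (selective desilylation).

**Step 16**
Reactants: 27 cyclopentanol
Product: 28 (2S,3S,5R,8S,9S,10R)-2-(1-bromoethenyl)-8,9-bis(tert-butyldimethylsilyloxy)-6-{[(4-methoxybenzyl)oxy]methyl}-10-methylspiro[4.5]dec-6-en-3-yl 4-methylbenzenesulfonate
Conditions: TsCl, DMAP, pyridine/CH2Cl2, 25 °C
Reagents that add atoms: 4-methylbenzenesulfonyl chloride, Cc1ccc(cc1)S(=O)(=O)Cl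
Why: Sulfonylation at oxygen keeps the configuration and gives a leaving group without acidic α-hydrogens, trans to the bromovinyl group (tosylation).

**Step 17**
Reactants: 28 trans bromovinyl tosylate
Product: 31 bis-silyl PMB-protected spiro α-methylene-γ-butyrolactone (configuration at all six stereocentres as in the target), via alkenyllithium 29 (not isolated), via lithium carboxylate 30 (not isolated)
Conditions: t-BuLi (2.05 equiv), THF/Et2O/pentane, −100 °C, 5 min; CO2 (dry gas), −100 → −78 °C; then HMPA, −78 → 45 °C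
Reagents that add atoms: carbon dioxide, O=C=O
Why: Bromine–lithium exchange gives the 1-substituted alkenyllithium, which adds to CO2 to form the bond between the exo-methylene-bearing carbon and the carbonyl carbon, and the resulting lithium acrylate then displaces the neighbouring tosylate intramolecularly to form the lactone O–C bond. The closest known reaction types are the carboxylation of alkenyllithiums with CO2 and the lactonisation of carboxylates onto sulfonates, run here as one cascade. The lactone ring closes in the 5-exo-tet mode. The carbinol stereocentre is set by SN2 inversion of the tosylate, whose trans relation to the alkenyl group (from the Evans syn aldol) forces the cis ring fusion; no other stereocentre is touched. The step needs exchange and CO2 capture to outrun 3-exo-tet attack of the alkenyllithium on the tosylate-bearing carbon, which the very low temperature, the sp2 carbanion and the absence of acidic sulfonate hydrogens should secure; it also needs substitution to beat elimination, which the weakly basic carboxylate and the five-membered transition state should secure.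

**Step 18**
Reactants: 31 protected lactone
Product: 32 bis-silyl spiro α-methylene lactone with free primary allylic alcohol
Conditions: DDQ, CH2Cl2/pH 7 buffer, 0 °C
Reagents that add atoms: none
Why: Single-electron oxidation of the electron-rich benzyl ether and hydrolysis of the oxocarbenium ion frees the primary alcohol under neutral conditions that spare the lactone and silyl ethers (oxidative PMB cleavage).

**Step 19**
Reactants: 32 primary allylic alcohol; 33 (2Z)-2-methylbut-2-enoic acid (angelic acid)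
Product: 35 bis-silyl ether of the target angelate, via mixed Yamaguchi anhydride 34 (not isolated)
Conditions: 33, 2,4,6-trichlorobenzoyl chloride, Et3N, toluene, 25 °C; then 32, DMAP, 25 °C
Reagents that add atoms: none
Why: Acyl transfer from the mixed anhydride to the unhindered primary alcohol at room temperature should keep the Z geometry of the angelate (Yamaguchi esterification).

**Step 20**
Reactants: 35 bis-silyl ether of the target
Product: 36 target CNP0224912.1
Conditions: HF·pyridine, pyridine/THF, 0 → 25 °C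
Reagents that add atoms: none
Why: Buffered fluoride cleaves both secondary silyl ethers without acyl migration, ester isomerisation or addition to the α-methylene lactone (desilylation).

**Compound list**

1 | (E)-but-2-enal | C/C=C/C=O | starting material
2 | tert-butyl 3-oxobutanoate | CC(=O)CC(=O)OC(C)(C)C | starting material
3 | tert-butyl (3S)-2-acetyl-3-methyl-5-oxopentanoate (C2 epimers) | O=CC[C@H](C)C(C(C)=O)C(=O)OC(C)(C)C | intermediate
4 | tert-butyl (6S)-6-methyl-2-oxocyclohex-3-ene-1-carboxylate (C1 epimers) | O=C1C=CC[C@H](C)C1C(=O)OC(C)(C)C | intermediate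
5 | (5S)-5-methylcyclohex-2-en-1-one | O=C1C=CC[C@H](C)C1 | intermediate
6 | 3-bromobut-3-en-1-ol | OCCC(Br)=C | starting material
7 | 3-bromobut-3-enoic acid | OC(=O)CC(Br)=C | intermediate
8 | (4R)-4-benzyl-1,3-oxazolidin-2-one | O=C1OC[C@@H](Cc2ccccc2)N1 | starting material
9 | 3-bromobut-3-enoic pivalic anhydride | C=C(Br)CC(=O)OC(=O)C(C)(C)C | intermediate
10 | (4R)-4-benzyl-3-(3-bromobut-3-enoyl)-1,3-oxazolidin-2-one | C=C(Br)CC(=O)N1C(=O)OC[C@H]1Cc2ccccc2 | intermediate
11 | 2-chloroacetaldehyde | ClCC=O | starting material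
12 | (Z)-dibutylboron enolate of imide 10 | C=C(Br)/C=C(\OB(CCCC)CCCC)N1C(=O)OC[C@H]1Cc2ccccc2 | intermediate
13 | (4R)-4-benzyl-3-[(2R,3R)-2-(1-bromoethenyl)-4-chloro-3-hydroxybutanoyl]-1,3-oxazolidin-2-one | O=C([C@H](C(Br)=C)[C@@H](O)CCl)N1C(=O)OC[C@H]1Cc2ccccc2 | intermediate
14 | (4R)-4-benzyl-3-[(2R,3R)-2-(1-bromoethenyl)-4-chloro-3-(triethylsilyloxy)butanoyl]-1,3-oxazolidin-2-one | O=C([C@H](C(Br)=C)[C@@H](O[Si](CC)(CC)CC)CCl)N1C(=O)OC[C@H]1Cc2ccccc2 | intermediate
15 | (2S,3R)-2-(1-bromoethenyl)-4-chloro-3-(triethylsilyloxy)butan-1-ol | OC[C@H](C(Br)=C)[C@@H](O[Si](CC)(CC)CC)CCl | intermediate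
16 | (2S,3R)-2-(1-bromoethenyl)-4-chloro-3-(triethylsilyloxy)butyl trifluoromethanesulfonate | O=S(=O)(OC[C@H](C(Br)=C)[C@@H](O[Si](CC)(CC)CC)CCl)C(F)(F)F | intermediate
17 | (5S,6R)-6-[(2S,3R)-2-(1-bromoethenyl)-4-chloro-3-(triethylsilyloxy)butyl]-5-methylcyclohex-2-en-1-one | O=C1C=CC[C@H](C)[C@H]1C[C@H](C(Br)=C)[C@@H](O[Si](CC)(CC)CC)CCl | intermediate
18 | (2S,3S,5R,10S)-2-(1-bromoethenyl)-10-methyl-3-(triethylsilyloxy)spiro[4.5]dec-7-en-6-one | CC[Si](CC)(CC)O[C@H]2C[C@@]3(C[C@@H]2C(Br)=C)C(=O)C=CC[C@@H]3C | intermediate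
19 | tributyl(iodomethyl)stannane | CCCC[Sn](CCCC)(CCCC)CI | starting material
20 | (4-methoxyphenyl)methanol | COc1ccc(CO)cc1 | starting material
21 | tributyl{[(4-methoxybenzyl)oxy]methyl}stannane | CCCC[Sn](CCCC)(CCCC)COCc1ccc(OC)cc1 | intermediate
22 | (2S,3S,5R,10S)-2-(1-bromoethenyl)-6-{[(4-methoxybenzyl)oxy]methyl}-10-methyl-3-(triethylsilyloxy)spiro[4.5]dec-7-en-6-ol (C6 epimers) | CC[Si](CC)(CC)O[C@H]2C[C@@]3(C[C@@H]2C(Br)=C)C(O)(COCc4ccc(OC)cc4)C=CC[C@@H]3C | intermediate
23 | (2S,3S,5R,10S)-2-(1-bromoethenyl)-6-{[(4-methoxybenzyl)oxy]methyl}-10-methyl-3-(triethylsilyloxy)spiro[4.5]dec-6-en-8-one | CC[Si](CC)(CC)O[C@H]2C[C@@]3(C[C@@H]2C(Br)=C)C(COCc4ccc(OC)cc4)=CC(=O)C[C@@H]3C | intermediate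
24 | (2S,3S,5R,9S,10R)-2-(1-bromoethenyl)-9-hydroxy-6-{[(4-methoxybenzyl)oxy]methyl}-10-methyl-3-(triethylsilyloxy)spiro[4.5]dec-6-en-8-one | CC[Si](CC)(CC)O[C@H]2C[C@@]3(C[C@@H]2C(Br)=C)C(COCc4ccc(OC)cc4)=CC(=O)[C@@H](O)[C@@H]3C | intermediate
25 | (2S,3S,5R,8S,9S,10R)-2-(1-bromoethenyl)-6-{[(4-methoxybenzyl)oxy]methyl}-10-methyl-3-(triethylsilyloxy)spiro[4.5]dec-6-ene-8,9-diol | CC[Si](CC)(CC)O[C@H]2C[C@@]3(C[C@@H]2C(Br)=C)C(COCc4ccc(OC)cc4)=C[C@H](O)[C@@H](O)[C@@H]3C | intermediate
26 | (2S,3S,5R,8S,9S,10R)-2-(1-bromoethenyl)-8,9-bis(tert-butyldimethylsilyloxy)-6-{[(4-methoxybenzyl)oxy]methyl}-10-methyl-3-(triethylsilyloxy)spiro[4.5]dec-6-ene | CC[Si](CC)(CC)O[C@H]2C[C@@]3(C[C@@H]2C(Br)=C)C(COCc4ccc(OC)cc4)=C[C@H](O[Si](C)(C)C(C)(C)C)[C@@H](O[Si](C)(C)C(C)(C)C)[C@@H]3C | intermediate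
27 | (2S,3S,5R,8S,9S,10R)-2-(1-bromoethenyl)-8,9-bis(tert-butyldimethylsilyloxy)-6-{[(4-methoxybenzyl)oxy]methyl}-10-methylspiro[4.5]dec-6-en-3-ol | O[C@H]2C[C@@]3(C[C@@H]2C(Br)=C)C(COCc4ccc(OC)cc4)=C[C@H](O[Si](C)(C)C(C)(C)C)[C@@H](O[Si](C)(C)C(C)(C)C)[C@@H]3C | intermediate
28 | 3-yl 4-methylbenzenesulfonate of 27 (tosylate trans to the 1-bromoethenyl group) | Cc1ccc(cc1)S(=O)(=O)O[C@H]2C[C@@]3(C[C@@H]2C(Br)=C)C(COCc4ccc(OC)cc4)=C[C@H](O[Si](C)(C)C(C)(C)C)[C@@H](O[Si](C)(C)C(C)(C)C)[C@@H]3C | intermediate
29 | alkenyllithium from 28 (Br replaced by Li) | Cc1ccc(cc1)S(=O)(=O)O[C@H]2C[C@@]3(C[C@@H]2C([Li])=C)C(COCc4ccc(OC)cc4)=C[C@H](O[Si](C)(C)C(C)(C)C)[C@@H](O[Si](C)(C)C(C)(C)C)[C@@H]3C | intermediate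
30 | lithium 2-substituted acrylate from 29 and CO2 | Cc1ccc(cc1)S(=O)(=O)O[C@H]2C[C@@]3(C[C@@H]2C(=C)C(=O)O[Li])C(COCc4ccc(OC)cc4)=C[C@H](O[Si](C)(C)C(C)(C)C)[C@@H](O[Si](C)(C)C(C)(C)C)[C@@H]3C | intermediate
31 | spiro cis-fused α-methylene-γ-butyrolactone with 8,9-bis(tert-butyldimethylsilyloxy) groups and a (4-methoxybenzyl)oxymethyl group (lactone carbinol carbon R, ring-fusion carbon R, spiro carbon R) | C=C1C(=O)O[C@@H]2C[C@@]3(C[C@H]12)C(COCc4ccc(OC)cc4)=C[C@H](O[Si](C)(C)C(C)(C)C)[C@@H](O[Si](C)(C)C(C)(C)C)[C@@H]3C | intermediate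
32 | primary allylic alcohol from 31 (PMB removed) | C=C1C(=O)O[C@@H]2C[C@@]3(C[C@H]12)C(CO)=C[C@H](O[Si](C)(C)C(C)(C)C)[C@@H](O[Si](C)(C)C(C)(C)C)[C@@H]3C | intermediate
33 | (2Z)-2-methylbut-2-enoic acid (angelic acid) | OC(=O)/C(C)=C\C | starting material
34 | (2Z)-2-methylbut-2-enoic 2,4,6-trichlorobenzoic anhydride | O=C(OC(=O)/C(C)=C\C)c1c(Cl)cc(Cl)cc1Cl | intermediate
35 | bis(tert-butyldimethylsilyl) ether of the target angelate | C=C1C(=O)O[C@@H]2C[C@@]3(C[C@H]12)C(COC(=O)/C(C)=C\C)=C[C@H](O[Si](C)(C)C(C)(C)C)[C@@H](O[Si](C)(C)C(C)(C)C)[C@@H]3C | intermediate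
36 | CNP0224912.1: spiro cis-fused α-methylene-γ-butyrolactone with trans-diol, ring methyl and (Z)-2-methylbut-2-enoyloxymethyl group | C=C1C(=O)O[C@@H]2C[C@@]3(C[C@H]12)C(COC(=O)/C(C)=C\C)=C[C@H](O)[C@@H](O)[C@@H]3C | target

**Step count.** Total: 20 steps. Longest linear sequence: 18 steps (from 6 through steps 2–8 and 10–20).

**Steps most likely to fail**

1. Step 17. The alkenyllithium may attack the tosylate-bearing carbon in a 3-exo-tet closure (methylenecyclopropane formation), t-BuLi may attack the sulfonate, or slow displacement by the lithium carboxylate may let elimination compete. The fallback separates carboxylation from ring closure. It sets out from alcohol 27: bromine–lithium exchange with t-BuLi (3.1 equiv, the alkoxide forming first) and a CO2 quench would give the hydroxy acid F1. Mitsunobu lactonisation (PPh3, DIAD, toluene, high dilution) would then activate the carbinol and close the ring with inversion, returning to the route at lactone 31.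

2. Step 8. The ring-closing displacement at the primary chloride next to the silyloxy carbon may be slow, so that proton transfer between enolates, γ-deprotonation and O-alkylation erode the spiroannulation. The fallback sets out from enone 5 and triflate 16 and stops after the first alkylation to isolate the monoalkylated enone 17. Finkelstein exchange (NaI, acetone, reflux) would give the primary iodide F2, which would be closed with KN(SiMe3)2 in THF at −78 → 0 °C, where the iodide should react before the enolate equilibrates. It returns to the route at spiro enone 18.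

3. Step 10. Halogen–lithium exchange between the alkoxymethyllithium (or residual n-BuLi) and the vinyl bromide may compete with carbonyl addition. The fallback uses a Grignard reagent that does not exchange. It sets out from spiro enone 18: addition of (i-PrO)Me2SiCH2MgCl (from the chloromethylsilane and Mg, THF, 0 °C) would give the silylmethyl carbinol F3. Tamao–Fleming oxidation (H2O2, KF, KHCO3, THF/MeOH) would give the diol F4. Selective etherification of the primary hydroxyl (NaH, 1 equiv, 4-methoxybenzyl chloride, THF, 0 °C) would return to the route at carbinol 22.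

**Further compounds**

F1 | step 17 | 2-[(2R,3S,5R,8S,9S,10R)-8,9-bis(tert-butyldimethylsilyloxy)-3-hydroxy-6-{[(4-methoxybenzyl)oxy]methyl}-10-methylspiro[4.5]dec-6-en-2-yl]prop-2-enoic acid | O[C@H]2C[C@@]3(C[C@@H]2C(=C)C(=O)O)C(COCc4ccc(OC)cc4)=C[C@H](O[Si](C)(C)C(C)(C)C)[C@@H](O[Si](C)(C)C(C)(C)C)[C@@H]3C
F2 | step 8 | (5S,6R)-6-[(2S,3R)-2-(1-bromoethenyl)-4-iodo-3-(triethylsilyloxy)butyl]-5-methylcyclohex-2-en-1-one | O=C1C=CC[C@H](C)[C@H]1C[C@H](C(Br)=C)[C@@H](O[Si](CC)(CC)CC)CI
F3 | step 10 | (2S,3S,5R,10S)-2-(1-bromoethenyl)-6-{[dimethyl(propan-2-yloxy)silyl]methyl}-10-methyl-3-(triethylsilyloxy)spiro[4.5]dec-7-en-6-ol (C6 epimers) | CC[Si](CC)(CC)O[C@H]2C[C@@]3(C[C@@H]2C(Br)=C)C(O)(C[Si](C)(C)OC(C)C)C=CC[C@@H]3C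
F4 | step 10 | (2S,3S,5R,10S)-2-(1-bromoethenyl)-6-(hydroxymethyl)-10-methyl-3-(triethylsilyloxy)spiro[4.5]dec-7-en-6-ol (C6 epimers) | CC[Si](CC)(CC)O[C@H]2C[C@@]3(C[C@@H]2C(Br)=C)C(O)(CO)C=CC[C@@H]3C
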